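The route rests on disconnecting the junction bond C1–C2 (cembrane numbering: C1 = ring-fusion CH, C2 = O–CH) shared by the 14-membered carbocycle and the α-methylene-γ-butyrolactone. The homoallylic array O–C2–C1–C15(=C17H2)–C16(=O) is the retron of a 2-alkoxycarbonylallylboration. An open-chain (E)-enal carrying, at the far terminus, a geometrically defined methyl 2-(borylmethyl)alk-2-enoate cyclises under chiral phosphoric acid catalysis. This forms C1–C2, both new stereocentres, the exocyclic methylene and the 14-membered ring, and the resulting borate lactonises in the same flask to the trans-fused lactone. The chain comes from geranyl acetate by two catalytic asymmetric vinylogous Mukaiyama aldol additions.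

Key step: step 17

Remark on the chemistry: the target is read as (1R,2S,6S,10S) with a trans-fused lactone and three E ring alkenes (C6 = CH–OAc, C10 = CH–OH). The (S,S)-enantiomer of the bisphosphoramide catalyst is taken to be the one that delivers the dienolate to the Si face of the enals, and (R)-TRIP to direct allylboration to the Re face of an aldehyde.

Step 1
Reactants: 1 geranyl acetate
Product: 3 (2E)-3-methyl-6-oxohex-2-en-1-yl acetate, via ozonide 2 (not isolated)
Conditions: O3 (1.0 equiv, Sudan Red 7B end-point), CH2Cl2, −78 °C; then Me2S, −78 °C to rt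
Reagents that add atoms: ozone, O=[O+][O-]
Why: Ozonolysis with reductive work-up, in which the electron-rich 6,7-alkene should react far faster than the 2,3-alkene deactivated by the allylic acetate, so that only the isopropylidene end is cleaved.

Step 2
Reactants: 3 (2E)-3-methyl-6-oxohex-2-en-1-yl acetate
Product: 5 (2E)-3-methylhept-2-en-6-yn-1-ol, via alkynyl acetate 4 (not isolated)
Conditions: Ohira–Bestmann reagent, K2CO3, MeOH, 0 °C to rt
Reagents that add atoms: dimethyl (1-diazo-2-oxopropyl)phosphonate, COP(=O)(OC)C(=[N+]=[N-])C(C)=O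
Why: Ohira–Bestmann (Seyferth–Gilbert) homologation should turn the aldehyde into the terminal alkyne while the K2CO3/MeOH medium methanolyses the allylic acetate in the same flask.

Step 3
Reactants: 5 (2E)-3-methylhept-2-en-6-yn-1-ol
Product: 6 (2E)-3-methylhept-2-en-6-ynal
Conditions: activated MnO2, CH2Cl2, rt
Reagents that add atoms: none
Why: Allylic oxidation with MnO2 should give the (E)-enal without touching the terminal alkyne.

Step 4
Reactants: 7 ethyl 3-methylbut-2-enoate
Product: 9 1-(tert-butyldimethylsilyloxy)-1-ethoxy-3-methylbuta-1,3-diene, via lithium dienolate 8 (not isolated)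
Conditions: LDA, THF, −78 °C; then TBSCl, DMPU, −78 °C to rt
Reagents that add atoms: tert-butyldimethylsilyl chloride, CC(C)(C)[Si](C)(C)Cl
Why: Kinetic γ-deprotonation of the enoate and O-silylation of the extended enolate (silyl ketene acetal formation) should give the dienolate, whose ketene acetal geometry is irrelevant because that carbon becomes the ester carbon again.

Step 5
Reactants: 6 (2E)-3-methylhept-2-en-6-ynal; 9 1-(tert-butyldimethylsilyloxy)-1-ethoxy-3-methylbuta-1,3-diene
Product: 10 ethyl (2E,5S,6E)-5-hydroxy-3,7-dimethylundeca-2,6-dien-10-ynoate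
Conditions: SiCl4, (S,S)-pentamethylene-linked bis(BINAM-phosphoramide) catalyst (5 mol%), i-Pr2NEt (10 mol%), CH2Cl2, −78 °C; aq. NaHCO3/KF
Reagents that add atoms: none
Why: Lewis-base-activated SiCl4 vinylogous Mukaiyama aldol addition, in which the chiral phosphoramide-bound trichlorosilyl cation activates the enal and the dienolate attacks through its γ-carbon on the Si face, should set the (5S) carbinol (later C10) and, from the s-trans dienolate, the (2E) enoate.

Step 6
Reactants: 10 ethyl (2E,5S,6E)-5-hydroxy-3,7-dimethylundeca-2,6-dien-10-ynoate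
Product: 11 ethyl (2E,5S,6E)-5-[(tert-butyldimethylsilyl)oxy]-3,7-dimethylundeca-2,6-dien-10-ynoate
Conditions: TBSCl, imidazole, DMF, rt
Reagents that add atoms: tert-butyldimethylsilyl chloride, CC(C)(C)[Si](C)(C)Cl
Why: Standard silylation of the secondary allylic alcohol installs the one silyl ether that has to survive until the last step.

Step 7
Reactants: 11 ethyl (2E,5S,6E)-5-[(tert-butyldimethylsilyl)oxy]-3,7-dimethylundeca-2,6-dien-10-ynoate
Product: 12 (2E,5S,6E)-5-[(tert-butyldimethylsilyl)oxy]-3,7-dimethylundeca-2,6-dien-10-yn-1-ol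
Conditions: i-Bu2AlH (2.5 equiv), CH2Cl2, −78 °C; Rochelle salt
Reagents that add atoms: none
Why: 1,2-Reduction of the enoate by i-Bu2AlH at low temperature should give the allylic alcohol, the alkyne and silyl ether being inert.

Step 8
Reactants: 12 (2E,5S,6E)-5-[(tert-butyldimethylsilyl)oxy]-3,7-dimethylundeca-2,6-dien-10-yn-1-ol
Product: 13 (2E,5S,6E)-5-[(tert-butyldimethylsilyl)oxy]-3,7-dimethylundeca-2,6-dien-10-ynal
Conditions: activated MnO2, CH2Cl2, rt
Reagents that add atoms: none
Why: Allylic oxidation with MnO2 should give the (E)-enal for the second chain extension.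

Step 9
Reactants: 13 (2E,5S,6E)-5-[(tert-butyldimethylsilyl)oxy]-3,7-dimethylundeca-2,6-dien-10-ynal; 9 1-(tert-butyldimethylsilyloxy)-1-ethoxy-3-methylbuta-1,3-diene
Product: 14 ethyl (2E,5S,6E,9S,10E)-9-[(tert-butyldimethylsilyl)oxy]-5-hydroxy-3,7,11-trimethylpentadeca-2,6,10-trien-14-ynoate
Conditions: SiCl4, (S,S)-pentamethylene-linked bis(BINAM-phosphoramide) catalyst (5 mol%), i-Pr2NEt (10 mol%), CH2Cl2, −78 °C; aq. NaHCO3/KF
Reagents that add atoms: none
Why: A second catalyst-controlled vinylogous Mukaiyama aldol addition on the Si face of the enal should set the (5S) carbinol (later C6), the existing silyloxy centre being too remote (1,5) to interfere.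

Step 10
Reactants: 14 ethyl (2E,5S,6E,9S,10E)-9-[(tert-butyldimethylsilyl)oxy]-5-hydroxy-3,7,11-trimethylpentadeca-2,6,10-trien-14-ynoate
Product: 15 (2E,5S,6E,9S,10E)-9-[(tert-butyldimethylsilyl)oxy]-3,7,11-trimethylpentadeca-2,6,10-trien-14-yne-1,5-diol
Conditions: i-Bu2AlH (3.5 equiv), CH2Cl2, −78 °C; Rochelle salt
Reagents that add atoms: none
Why: Reduction of the enoate by i-Bu2AlH should give the primary allylic alcohol next to the free secondary one.

Step 11
Reactants: 15 (2E,5S,6E,9S,10E)-9-[(tert-butyldimethylsilyl)oxy]-3,7,11-trimethylpentadeca-2,6,10-trien-14-yne-1,5-diol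
Product: 16 (2E,5S,6E,9S,10E)-9-[(tert-butyldimethylsilyl)oxy]-3,7,11-trimethyl-1,5-bis(triethylsilyloxy)pentadeca-2,6,10-trien-14-yne
Conditions: TESCl (2.5 equiv), imidazole, CH2Cl2, 0 °C to rt
Reagents that add atoms: chlorotriethylsilane, CC[Si](Cl)(CC)CC
Why: Bis-silylation masks both hydroxyls for the strongly basic and hydridic steps with a group that can later be removed without loss of the TBS ether.

Step 12
Reactants: 16 (2E,5S,6E,9S,10E)-9-[(tert-butyldimethylsilyl)oxy]-3,7,11-trimethyl-1,5-bis(triethylsilyloxy)pentadeca-2,6,10-trien-14-yne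
Product: 18 methyl (6E,8S,10E,12S,14E)-8-[(tert-butyldimethylsilyl)oxy]-6,10,14-trimethyl-12,16-bis(triethylsilyloxy)hexadeca-6,10,14-trien-2-ynoate, via lithium acetylide 17 (not isolated)
Conditions: n-BuLi, THF, −78 °C; then ClCO2Me, −78 to 0 °C
Reagents that add atoms: methyl chloroformate, COC(=O)Cl
Why: Deprotonation of the terminal alkyne and C-acylation of the acetylide with the chloroformate should give the ynoate that carries C15 and C16.

Step 13
Reactants: 18 methyl (6E,8S,10E,12S,14E)-8-[(tert-butyldimethylsilyl)oxy]-6,10,14-trimethyl-12,16-bis(triethylsilyloxy)hexadeca-6,10,14-trien-2-ynoate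
Product: 20 methyl (2Z,6E,8S,10E,12S,14E)-8-[(tert-butyldimethylsilyl)oxy]-6,10,14-trimethyl-2-[(4,4,5,5-tetramethyl-1,3,2-dioxaborolan-2-yl)methyl]-12,16-bis(triethylsilyloxy)hexadeca-2,6,10,14-tetraenoate, via vinylalane 19 (not isolated)
Conditions: i-Bu2AlH, HMPA, THF, 0 °C; then ICH2Bpin, 0 °C to rt
Reagents that add atoms: 2-(iodomethyl)-4,4,5,5-tetramethyl-1,3,2-dioxaborolane, ICB1OC(C)(C)C(C)(C)O1
Why: Conjugate syn-hydroalumination of the ynoate by the i-Bu2AlH–HMPA complex should give the α-alumino acrylate with H and Al cis, and its alkylation with the iodomethylboronate with retention places the chain cis to the ester, that is trans to CH2B (crotyl-type E allylboronate).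

Step 14
Reactants: 20 methyl (2Z,6E,8S,10E,12S,14E)-8-[(tert-butyldimethylsilyl)oxy]-6,10,14-trimethyl-2-[(4,4,5,5-tetramethyl-1,3,2-dioxaborolan-2-yl)methyl]-12,16-bis(triethylsilyloxy)hexadeca-2,6,10,14-tetraenoate
Product: 21 methyl (2Z,6E,8S,10E,12S,14E)-8-[(tert-butyldimethylsilyl)oxy]-12,16-dihydroxy-6,10,14-trimethyl-2-[(4,4,5,5-tetramethyl-1,3,2-dioxaborolan-2-yl)methyl]hexadeca-2,6,10,14-tetraenoate
Conditions: PPTS (0.2 equiv), MeOH/CH2Cl2, 0 °C, monitored
Reagents that add atoms: none
Why: Mild acid methanolysis should cleave the primary and secondary TES ethers much faster than the secondary TBS ether and leaves the pinacol allylboronate intact.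

Step 15
Reactants: 21 methyl (2Z,6E,8S,10E,12S,14E)-8-[(tert-butyldimethylsilyl)oxy]-12,16-dihydroxy-6,10,14-trimethyl-2-[(4,4,5,5-tetramethyl-1,3,2-dioxaborolan-2-yl)methyl]hexadeca-2,6,10,14-tetraenoate
Product: 22 methyl (2Z,6E,8S,10E,12S,14E)-8-[(tert-butyldimethylsilyl)oxy]-12-hydroxy-6,10,14-trimethyl-16-oxo-2-[(4,4,5,5-tetramethyl-1,3,2-dioxaborolan-2-yl)methyl]hexadeca-2,6,10,14-tetraenoate
Conditions: activated MnO2, CH2Cl2, 0 °C to rt, monitored
Reagents that add atoms: none
Why: MnO2 should oxidise the primary allylic alcohol much faster than the hindered secondary one, and the ester-bearing allylboronate is too unreactive to add to the new enal without acid.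

Step 16
Reactants: 22 methyl (2Z,6E,8S,10E,12S,14E)-8-[(tert-butyldimethylsilyl)oxy]-12-hydroxy-6,10,14-trimethyl-16-oxo-2-[(4,4,5,5-tetramethyl-1,3,2-dioxaborolan-2-yl)methyl]hexadeca-2,6,10,14-tetraenoate
Product: 23 methyl (2Z,6E,8S,10E,12S,14E)-12-acetoxy-8-[(tert-butyldimethylsilyl)oxy]-6,10,14-trimethyl-16-oxo-2-[(4,4,5,5-tetramethyl-1,3,2-dioxaborolan-2-yl)methyl]hexadeca-2,6,10,14-tetraenoate
Conditions: Ac2O, pyridine, DMAP (cat.), CH2Cl2, 0 °C
Reagents that add atoms: acetic anhydride, CC(=O)OC(C)=O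
Why: DMAP-catalysed acylation of the only free hydroxyl installs the C6 acetate under conditions mild enough to avoid vinylogous elimination from the enal.

Step 17
Reactants: 23 methyl (2Z,6E,8S,10E,12S,14E)-12-acetoxy-8-[(tert-butyldimethylsilyl)oxy]-6,10,14-trimethyl-16-oxo-2-[(4,4,5,5-tetramethyl-1,3,2-dioxaborolan-2-yl)methyl]hexadeca-2,6,10,14-tetraenoate
Product: 25 (1R,2S,3E,6S,7E,10S,11E)-6-acetoxy-10-[(tert-butyldimethylsilyl)oxy]cembra-3,7,11,15(17)-tetraen-16,2-olide, via macrocyclic borate 24 (not isolated)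
Conditions: (R)-TRIP [3,3'-bis(2,4,6-triisopropylphenyl)-1,1'-binaphthyl-2,2'-diyl hydrogen phosphate] (20 mol%), 4 Å MS, toluene (0.002 M, 23 added by syringe pump), 40 °C; then 60 °C
Reagents that add atoms: none
Why: The phosphoric acid hydrogen-bonds to a boronate oxygen and to the formyl hydrogen, the enal carbonyl binds boron, and the γ-carbon of the allylboronate (C1) adds to the aldehyde carbon (C2) through a six-membered chair (Zimmerman–Traxler) transition state, an intramolecular use of the acid-catalysed allylboration of aldehydes by 2-alkoxycarbonyl allylboronates and of the chiral-phosphoric-acid-catalysed allylboration of enals. The 14-membered carbocycle closes by 14-exo-trig attack on the carbonyl, and the borate oxygen of 24 then closes the lactone by 5-exo-trig acyl substitution on the methyl ester with loss of MeOBpin. The relative configuration follows from the boronate geometry: with the chain trans to CH2B both tethers sit equatorial in the chair, which gives the anti adduct and hence the trans-fused lactone. The absolute configuration is set by the catalyst, (R)-TRIP directing attack to the Re face of the enal, which corresponds to (2S) and, through the chair, to (1R). The step needs ring closure over oligomerisation (high dilution and slow addition, helped by three E-trisubstituted alkenes that pre-organise the chain), 1,2- over 1,4-addition and γ- over α-attack (both inherent to the closed transition state), and catalyst over background control (the ester-bearing allylboronate is nearly inert without acid). The acid is too weak to ionise the allylic acetate or the new allylic carbinol.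

Step 18
Reactants: 25 (1R,2S,3E,6S,7E,10S,11E)-6-acetoxy-10-[(tert-butyldimethylsilyl)oxy]cembra-3,7,11,15(17)-tetraen-16,2-olide
Product: 26 (1R,2S,3E,6S,7E,10S,11E)-6-acetoxy-10-hydroxycembra-3,7,11,15(17)-tetraen-16,2-olide (CNP0168244.1)
Conditions: HF·pyridine, pyridine, THF, 0 °C to rt
Reagents that add atoms: none
Why: Buffered fluoride desilylation should free the C10 hydroxyl while sparing the acetate and the α-methylene lactone, which a basic fluoride source could attack.

Compound list
1 | geranyl acetate, (2E)-3,7-dimethylocta-2,6-dien-1-yl acetate | CC(=O)OC/C=C(\C)CCC=C(C)C | starting material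
2 | ozonide (3,3-dimethyl-1,2,4-trioxolane) of the 6,7-alkene of 1 | CC(=O)OC/C=C(\C)CCC1OOC(C)(C)O1 | intermediate
3 | (2E)-3-methyl-6-oxohex-2-en-1-yl acetate | CC(=O)OC/C=C(\C)CCC=O | intermediate
4 | (2E)-3-methylhept-2-en-6-yn-1-yl acetate | CC(=O)OC/C=C(\C)CCC#C | intermediate
5 | (2E)-3-methylhept-2-en-6-yn-1-ol | OC/C=C(\C)CCC#C | intermediate
6 | (2E)-3-methylhept-2-en-6-ynal | O=C/C=C(\C)CCC#C | intermediate
7 | ethyl 3-methylbut-2-enoate | CCOC(=O)C=C(C)C | starting material
8 | lithium dienolate of 7 (lithium 1-ethoxy-3-methylbuta-1,3-dien-1-olate) | [Li]OC(OCC)=CC(C)=C | intermediate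
9 | 1-(tert-butyldimethylsilyloxy)-1-ethoxy-3-methylbuta-1,3-diene | C=C(C)C=C(OCC)O[Si](C)(C)C(C)(C)C | intermediate
10 | ethyl (2E,5S,6E)-5-hydroxy-3,7-dimethylundeca-2,6-dien-10-ynoate | CCOC(=O)/C=C(\C)C[C@H](O)/C=C(\C)CCC#C | intermediate
11 | ethyl (2E,5S,6E)-5-[(tert-butyldimethylsilyl)oxy]-3,7-dimethylundeca-2,6-dien-10-ynoate | CCOC(=O)/C=C(\C)C[C@H](O[Si](C)(C)C(C)(C)C)/C=C(\C)CCC#C | intermediate
12 | (2E,5S,6E)-5-[(tert-butyldimethylsilyl)oxy]-3,7-dimethylundeca-2,6-dien-10-yn-1-ol | OC/C=C(\C)C[C@H](O[Si](C)(C)C(C)(C)C)/C=C(\C)CCC#C | intermediate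
13 | (2E,5S,6E)-5-[(tert-butyldimethylsilyl)oxy]-3,7-dimethylundeca-2,6-dien-10-ynal | O=C/C=C(\C)C[C@H](O[Si](C)(C)C(C)(C)C)/C=C(\C)CCC#C | intermediate
14 | ethyl (2E,5S,6E,9S,10E)-9-[(tert-butyldimethylsilyl)oxy]-5-hydroxy-3,7,11-trimethylpentadeca-2,6,10-trien-14-ynoate | CCOC(=O)/C=C(\C)C[C@H](O)/C=C(\C)C[C@H](O[Si](C)(C)C(C)(C)C)/C=C(\C)CCC#C | intermediate
15 | (2E,5S,6E,9S,10E)-9-[(tert-butyldimethylsilyl)oxy]-3,7,11-trimethylpentadeca-2,6,10-trien-14-yne-1,5-diol | OC/C=C(\C)C[C@H](O)/C=C(\C)C[C@H](O[Si](C)(C)C(C)(C)C)/C=C(\C)CCC#C | intermediate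
16 | (2E,5S,6E,9S,10E)-9-[(tert-butyldimethylsilyl)oxy]-3,7,11-trimethyl-1,5-bis(triethylsilyloxy)pentadeca-2,6,10-trien-14-yne | CC[Si](CC)(CC)OC/C=C(\C)C[C@H](O[Si](CC)(CC)CC)/C=C(\C)C[C@H](O[Si](C)(C)C(C)(C)C)/C=C(\C)CCC#C | intermediate
17 | lithium acetylide of 16 | CC[Si](CC)(CC)OC/C=C(\C)C[C@H](O[Si](CC)(CC)CC)/C=C(\C)C[C@H](O[Si](C)(C)C(C)(C)C)/C=C(\C)CCC#C[Li] | intermediate
18 | methyl (6E,8S,10E,12S,14E)-8-[(tert-butyldimethylsilyl)oxy]-6,10,14-trimethyl-12,16-bis(triethylsilyloxy)hexadeca-6,10,14-trien-2-ynoate | CC[Si](CC)(CC)OC/C=C(\C)C[C@H](O[Si](CC)(CC)CC)/C=C(\C)C[C@H](O[Si](C)(C)C(C)(C)C)/C=C(\C)CCC#CC(=O)OC | intermediate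
19 | α-(diisobutylalumino) acrylate from 18 (Al cis to the vinylic H, chain cis to the ester) | CC[Si](CC)(CC)OC/C=C(\C)C[C@H](O[Si](CC)(CC)CC)/C=C(\C)C[C@H](O[Si](C)(C)C(C)(C)C)/C=C(\C)CC/C=C(/[Al](CC(C)C)CC(C)C)C(=O)OC | intermediate
20 | methyl (2Z,6E,8S,10E,12S,14E)-8-[(tert-butyldimethylsilyl)oxy]-6,10,14-trimethyl-2-[(4,4,5,5-tetramethyl-1,3,2-dioxaborolan-2-yl)methyl]-12,16-bis(triethylsilyloxy)hexadeca-2,6,10,14-tetraenoate | CC[Si](CC)(CC)OC/C=C(\C)C[C@H](O[Si](CC)(CC)CC)/C=C(\C)C[C@H](O[Si](C)(C)C(C)(C)C)/C=C(\C)CC/C=C(/CB1OC(C)(C)C(C)(C)O1)C(=O)OC | intermediate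
21 | methyl (2Z,6E,8S,10E,12S,14E)-8-[(tert-butyldimethylsilyl)oxy]-12,16-dihydroxy-6,10,14-trimethyl-2-[(4,4,5,5-tetramethyl-1,3,2-dioxaborolan-2-yl)methyl]hexadeca-2,6,10,14-tetraenoate | OC/C=C(\C)C[C@H](O)/C=C(\C)C[C@H](O[Si](C)(C)C(C)(C)C)/C=C(\C)CC/C=C(/CB1OC(C)(C)C(C)(C)O1)C(=O)OC | intermediate
22 | methyl (2Z,6E,8S,10E,12S,14E)-8-[(tert-butyldimethylsilyl)oxy]-12-hydroxy-6,10,14-trimethyl-16-oxo-2-[(4,4,5,5-tetramethyl-1,3,2-dioxaborolan-2-yl)methyl]hexadeca-2,6,10,14-tetraenoate | O=C/C=C(\C)C[C@H](O)/C=C(\C)C[C@H](O[Si](C)(C)C(C)(C)C)/C=C(\C)CC/C=C(/CB1OC(C)(C)C(C)(C)O1)C(=O)OC | intermediate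
23 | methyl (2Z,6E,8S,10E,12S,14E)-12-acetoxy-8-[(tert-butyldimethylsilyl)oxy]-6,10,14-trimethyl-16-oxo-2-[(4,4,5,5-tetramethyl-1,3,2-dioxaborolan-2-yl)methyl]hexadeca-2,6,10,14-tetraenoate | O=C/C=C(\C)C[C@H](OC(C)=O)/C=C(\C)C[C@H](O[Si](C)(C)C(C)(C)C)/C=C(\C)CC/C=C(/CB1OC(C)(C)C(C)(C)O1)C(=O)OC | intermediate
24 | methyl 2-[(1R,2S,3E,6S,7E,10S,11E)-6-acetoxy-10-[(tert-butyldimethylsilyl)oxy]-4,8,12-trimethyl-2-[(4,4,5,5-tetramethyl-1,3,2-dioxaborolan-2-yl)oxy]cyclotetradeca-3,7,11-trien-1-yl]acrylate | CC1(C)OB(O[C@H]2/C=C(\C)C[C@H](OC(C)=O)/C=C(\C)C[C@H](O[Si](C)(C)C(C)(C)C)/C=C(\C)CC[C@@H]2C(=C)C(=O)OC)OC1(C)C | intermediate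
25 | (1R,2S,3E,6S,7E,10S,11E)-6-acetoxy-10-[(tert-butyldimethylsilyl)oxy]cembra-3,7,11,15(17)-tetraen-16,2-olide (trans-fused α-methylene-γ-butyrolactone) | C=C1C(=O)O[C@H]2/C=C(\C)C[C@H](OC(C)=O)/C=C(\C)C[C@H](O[Si](C)(C)C(C)(C)C)/C=C(\C)CC[C@H]12 | intermediate
26 | (1R,2S,3E,6S,7E,10S,11E)-6-acetoxy-10-hydroxycembra-3,7,11,15(17)-tetraen-16,2-olide (CNP0168244.1) | C=C1C(=O)O[C@H]2/C=C(\C)C[C@H](OC(C)=O)/C=C(\C)C[C@H](O)/C=C(\C)CC[C@H]12 | target

Total step count: 18. Longest linear sequence: 17 (steps 1–3 and 5–18 from geranyl acetate; step 4 is a side branch that serves steps 5 and 9).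

Steps most likely to fail

1. Step 17. Oligomerisation may compete with ring closure, the ester-deactivated boronate may turn over slowly under the weak acid, or the catalyst may discriminate the enal faces incompletely and give the other trans-lactone diastereomer.

2. Step 13. The α-alumino acrylate may equilibrate through its allenolate before it is alkylated, which would erode the alkene geometry on which the trans ring fusion depends, or the alkylation may be sluggish. The fallback sets out from 18. Syn-hydrostannation with Bu3SnH and Pd(PPh3)4 would give the α-stannyl enoate F1 with tin cis to the vinylic hydrogen. Iododestannylation with I2 would give the α-iodo enoate F2 with retention. Negishi coupling of F2 with (pinacolboryl)methylzinc iodide under Pd(PPh3)4 would return to 20 with the geometry fixed by the hydrostannation.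

3. Step 5 (and in the same way step 9). Facial discrimination by the catalyst may be insufficient with a β,β-disubstituted aliphatic enal. The fallback sets out from 6 and 9 and moves the stereo-determining event to a ketone reduction. A BF3·OEt2-promoted vinylogous Mukaiyama aldol addition would give the racemic hydroxy ester F3. Dess–Martin periodinane would give the dienone F4. Corey–Bakshi–Shibata reduction with (R)-Me-CBS and catecholborane, the alkenyl group acting as the large substituent, should return to 10. The same three operations from 13 would return to 14.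

Further compounds
F1 | step 13 | methyl (2E,6E,8S,10E,12S,14E)-8-[(tert-butyldimethylsilyl)oxy]-6,10,14-trimethyl-2-(tributylstannyl)-12,16-bis(triethylsilyloxy)hexadeca-2,6,10,14-tetraenoate | CC[Si](CC)(CC)OC/C=C(\C)C[C@H](O[Si](CC)(CC)CC)/C=C(\C)C[C@H](O[Si](C)(C)C(C)(C)C)/C=C(\C)CC/C=C(/[Sn](CCCC)(CCCC)CCCC)C(=O)OC
F2 | step 13 | methyl (2E,6E,8S,10E,12S,14E)-8-[(tert-butyldimethylsilyl)oxy]-2-iodo-6,10,14-trimethyl-12,16-bis(triethylsilyloxy)hexadeca-2,6,10,14-tetraenoate | CC[Si](CC)(CC)OC/C=C(\C)C[C@H](O[Si](CC)(CC)CC)/C=C(\C)C[C@H](O[Si](C)(C)C(C)(C)C)/C=C(\C)CC/C=C(/I)C(=O)OC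
F3 | step 5 | racemic ethyl (2E,6E)-5-hydroxy-3,7-dimethylundeca-2,6-dien-10-ynoate | CCOC(=O)/C=C(\C)CC(O)/C=C(\C)CCC#C
F4 | step 5 | ethyl (2E,6E)-3,7-dimethyl-5-oxoundeca-2,6-dien-10-ynoate | CCOC(=O)/C=C(\C)CC(=O)/C=C(\C)CCC#C
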